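**Plan**

- Numbering is that of the germacrane skeleton: ring carbons C1–C10, lactone carbons C11–C13 (C12 carbonyl, C13 exocyclic CH2), C14 on C10, C15 on C4, with O6, O8, O14 and O15 on those carbons.
- Retrosynthesis: after removal of the C8 isovalerate, the C14 aldehyde and C13, the ten-membered ring is cut at C2–C3. This is the only ring bond with a C=C on each side (C1=C10 and C4=C5), so both carbons are allylic (C2 as a sulfonyl carbanion, C3 as a chloride), and the cut lies away from the C6–C8 stereotriad held in the cis-fused γ-lactone.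
- The open lactone is then cut at O6–C12 (lactonisation), C4=C5 (silicon-tethered ring-closing metathesis), C5–C6 (Weinreb ketone synthesis), C7–C8 (aldol) and C9–C10 (Negishi coupling).
- Forward: but-2-yne-1,4-diol gives the C8–C10/C1–C2/C14 aldehyde, and aldol, ketone formation and reduction build C6–C8. A temporary seven-membered silicon ring comes first, then the γ-lactone, then the carbocycle.
- Stereochemistry: C7 and C8 come from the (R)-4-benzyloxazolidinone syn-aldol, C6 from Felkin–Anh hydride delivery, the C1=C10 geometry from trans-hydroalumination/iodination and the C4=C5 geometry from the seven-membered metathesis ring. The C2 sulfone centre is erased.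

Key step: step 19

Step 1
Reactants: 1 but-2-yne-1,4-diol
Product: 2 4-{[tert-butyl(diphenyl)silyl]oxy}but-2-yn-1-ol
Conditions: NaH (1 equiv), THF, 0 °C; t-BuPh2SiCl (1 equiv), 0 °C → rt
Reagents that add atoms: tert-butyl(chloro)diphenylsilane, CC(C)(C)[Si](Cl)(c1ccccc1)c1ccccc1
Why: O-silylation of the monosodium alkoxide of a symmetrical diol (Williamson-type silyl ether formation) should stop after one silyl transfer and marks the future O14 with a group that is left alone until step 24.

Step 2
Reactants: 2 4-{[tert-butyl(diphenyl)silyl]oxy}but-2-yn-1-ol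
Product: 4 (Z)-4-{[tert-butyl(diphenyl)silyl]oxy}-3-iodobut-2-en-1-ol (iodine cis to CH2OH), via cyclic alkenylaluminate 3 (not isolated)
Conditions: NaAlH2(OCH2CH2OMe)2, THF, 0 °C; EtOAc; I2, THF, −78 °C; aqueous potassium sodium tartrate
Reagents that add atoms: iodine, II
Why: Hydroxyl-directed trans-hydroalumination of the propargylic alcohol puts hydride on the near alkyne carbon (C1) and aluminium on the far one (C10) inside a five-membered aluminate, and iodinolysis of the C–Al bond with retention should give the single vinyl iodide in which the future C9 site is cis to C2.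

Step 3
Reactants: 4 (Z)-4-{[tert-butyl(diphenyl)silyl]oxy}-3-iodobut-2-en-1-ol
Product: 5 tert-butyl{[(Z)-2-iodo-4-(phenylsulfanyl)but-2-en-1-yl]oxy}diphenylsilane
Conditions: PhSSPh, n-Bu3P, THF, 0 °C → rt
Reagents that add atoms: diphenyl disulfide, c1ccccc1SSc1ccccc1
Why: In this phosphine–disulfide thioetherification (Hata reaction) the alkoxyphosphonium ion of the primary allylic alcohol is displaced by thiolate in an SN2 step, which places sulfur on C2 as a sulfide that tolerates the organometallic, hydride and alkoxide steps ahead and is raised to the sulfone only in step 18.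

Step 4
Reactants: 5 tert-butyl{[(Z)-2-iodo-4-(phenylsulfanyl)but-2-en-1-yl]oxy}diphenylsilane
Product: 6 ethyl (E)-3-({[tert-butyl(diphenyl)silyl]oxy}methyl)-5-(phenylsulfanyl)pent-3-enoate (C9 cis to C2)
Conditions: BrZnCH2CO2Et (from BrCH2CO2Et and Zn), Pd(PPh3)4 (5 mol %), THF, 50 °C
Reagents that add atoms: ethyl bromoacetate, CCOC(=O)CBr
Why: Negishi coupling of the alkenyl iodide with the Reformatsky zinc enolate forms C9–C10 with retention of the olefin geometry and should give the β,γ-unsaturated ester without moving the double bond.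

Step 5
Reactants: 6 ethyl (E)-3-({[tert-butyl(diphenyl)silyl]oxy}methyl)-5-(phenylsulfanyl)pent-3-enoate
Product: 7 (E)-3-({[tert-butyl(diphenyl)silyl]oxy}methyl)-5-(phenylsulfanyl)pent-3-enal
Conditions: i-Bu2AlH (1.05 equiv), CH2Cl2, −78 °C; MeOH, aqueous potassium sodium tartrate; used at once
Reagents that add atoms: none
Why: Partial ester reduction stops at the tetrahedral aluminium hemiacetal at −78 °C, and the neutral tartrate work-up should release the β,γ-unsaturated aldehyde (C8) without conjugation.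

Step 6
Reactants: 8 4-tert-butoxy-4-oxobutanoic acid; 9 (R)-4-benzyl-1,3-oxazolidin-2-one
Product: 11 tert-butyl 4-[(4R)-4-benzyl-2-oxo-1,3-oxazolidin-3-yl]-4-oxobutanoate, via mixed pivalic anhydride 10 (not isolated)
Conditions: t-BuCOCl, Et3N, THF, −20 °C; then 9, LiCl, rt
Reagents that add atoms: none
Why: N-acylation of the oxazolidinone through the mixed pivalic anhydride takes place at the unhindered succinyl carbonyl and gives the imide whose α-CH2 is the future C7.

Step 7
Reactants: 11 tert-butyl 4-[(4R)-4-benzyl-2-oxo-1,3-oxazolidin-3-yl]-4-oxobutanoate; 7 (E)-3-({[tert-butyl(diphenyl)silyl]oxy}methyl)-5-(phenylsulfanyl)pent-3-enal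
Product: 13 syn-aldol imide tert-butyl (3R,4S,6E)-3-{[(4R)-4-benzyl-2-oxo-1,3-oxazolidin-3-yl]carbonyl}-6-({[tert-butyl(diphenyl)silyl]oxy}methyl)-4-hydroxy-8-(phenylsulfanyl)oct-6-enoate, via dibutylboron (Z)-enolate 12 (not isolated)
Conditions: n-Bu2BOTf, i-Pr2NEt, CH2Cl2, 0 °C; 7, −78 → 0 °C; pH 7 buffer/MeOH work-up without peroxide
Reagents that add atoms: none
Why: In this Evans syn-aldol reaction only the imide α-CH2 is enolised, the (Z)-boron enolate reacts through a Zimmerman–Traxler chair on the face left open by the benzyl group of the (R)-auxiliary and so sets C7 and C8 (7,8-syn, both as in the target), while the tert-butyl ester is too hindered to be attacked by the C8 aldolate and the peroxide-free work-up spares the sulfide.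

Step 8
Reactants: 13 syn-aldol imide
Product: 14 Weinreb amide tert-butyl (3R,4S,6E)-6-({[tert-butyl(diphenyl)silyl]oxy}methyl)-4-hydroxy-3-[methoxy(methyl)carbamoyl]-8-(phenylsulfanyl)oct-6-enoate
Conditions: MeNH(OMe)·HCl, AlMe3, THF, −20 → 0 °C
Reagents that add atoms: N,O-dimethylhydroxylamine hydrochloride, CNOC.Cl
Why: Aluminium amide aminolysis of the imide (Weinreb transamidation) is assisted by the free β-hydroxyl, releases the auxiliary and should leave the tert-butyl ester untouched.

Step 9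
Reactants: 14 Weinreb amide
Product: 15 tert-butyl (3R,4S,6E)-4-{[tert-butyl(dimethyl)silyl]oxy}-6-({[tert-butyl(diphenyl)silyl]oxy}methyl)-3-[methoxy(methyl)carbamoyl]-8-(phenylsulfanyl)oct-6-enoate
Conditions: t-BuMe2SiOTf, 2,6-lutidine, CH2Cl2, −78 → 0 °C
Reagents that add atoms: tert-butyldimethylsilyl trifluoromethanesulfonate, CC(C)(C)[Si](C)(C)OS(=O)(=O)C(F)(F)F
Why: Silyl triflate silylation of the hindered secondary alcohol blocks O8, so that later only O6 can close onto C12.

Step 10
Reactants: 15 O8-silylated Weinreb amide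
Product: 16 enone tert-butyl (3R,4S,6E)-3-[(2E)-but-2-enoyl]-4-{[tert-butyl(dimethyl)silyl]oxy}-6-({[tert-butyl(diphenyl)silyl]oxy}methyl)-8-(phenylsulfanyl)oct-6-enoate
Conditions: (E)-CH3CH=CHBr, t-BuLi (2 equiv), Et2O, −78 °C; then 15, THF, −78 → −40 °C; H2O
Reagents that add atoms: (E)-1-bromoprop-1-ene, C/C=C/Br
Why: In the Weinreb ketone synthesis the alkenyllithium adds once to give a chelated tetrahedral adduct that collapses only on work-up, which forms C5–C6 at the ketone level without touching the tert-butyl ester or the C7 centre.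

Step 11
Reactants: 16 enone
Product: 17 allylic alcohol tert-butyl (3S,4S,6E)-4-{[tert-butyl(dimethyl)silyl]oxy}-6-({[tert-butyl(diphenyl)silyl]oxy}methyl)-3-[(1S,2E)-1-hydroxybut-2-en-1-yl]-8-(phenylsulfanyl)oct-6-enoate
Conditions: LiBH(s-Bu)3, THF, −78 °C; AcOH, −78 °C; non-oxidative work-up
Reagents that add atoms: none
Why: In this Felkin–Anh 1,2-reduction of the acyclic enone the bulky hydride attacks C6 anti to the large C8 silyloxyalkyl branch on C7 and should give the (6S)-carbinol (O6 anti to C11, the arrangement that later makes the lactone cis), while the cold acidic quench keeps the alkoxide from closing onto the ester before the tether is on.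

Step 12
Reactants: 18 2-methylidenepropane-1,3-diol
Product: 19 2-{[(4-methoxybenzyl)oxy]methyl}prop-2-en-1-ol
Conditions: NaH (1 equiv), THF/DMF, 0 °C; 4-MeOC6H4CH2Cl, Bu4NI (cat.), rt
Reagents that add atoms: 4-methoxybenzyl chloride, COc1ccc(CCl)cc1
Why: Williamson monoetherification of the symmetrical diol through its monosodium alkoxide gives the C3–C4(=CH2)–C15 unit with O15 as an ether that cannot migrate and O3 free for the tether.

Step 13
Reactants: 17 allylic alcohol; 19 2-{[(4-methoxybenzyl)oxy]methyl}prop-2-en-1-ol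
Product: 21 mixed diisopropylsilyl ketal joining O6 of 17 to the hydroxyl oxygen (O3) of 19, via chlorosilyl ether 20 (not isolated)
Conditions: i-Pr2SiCl2 (1.5 equiv), imidazole, CH2Cl2, 0 °C; then 19 (2 equiv), rt
Reagents that add atoms: dichlorodi(propan-2-yl)silane, CC(C)[Si](Cl)(Cl)C(C)C
Why: In this stepwise substitution at silicon (temporary silicon tether) the hindered secondary alcohol uses up one Si–Cl bond only, and the resulting chlorosilane silylates the primary allylic alcohol to give the mixed bis-alkoxysilane.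

Step 14
Reactants: 21 mixed diisopropylsilyl ketal
Product: 22 2,2-diisopropyl-4,7-dihydro-1,3,2-dioxasilepine with the C7 chain on ring carbon C6 and CH2OPMB on ring carbon C4 (ring olefin C4=C5)
Conditions: second-generation Grubbs catalyst RuCl2(=CHPh)(PCy3)(H2IMes) (10 mol %), toluene (0.005 M), 80 °C, argon purge
Reagents that add atoms: none
Why: Ring-closing metathesis of the propenyl group with the 1,1-disubstituted olefin releases propene and forms C4=C5 inside a seven-membered 1,3-dioxa-2-silacycloheptene, a ring that can hold only the cis olefin, so that C3 must be cis to C6.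

Step 15
Reactants: 22 dioxasilepine
Product: 23 ene-1,4-diol tert-butyl ester (free O6–H and O3–H; C3 cis to C6)
Conditions: HF·pyridine, pyridine, THF, 0 °C
Reagents that add atoms: none
Why: In this silyl tether cleavage fluoride breaks both Si–O bonds of the dialkoxysilane, which is far more labile than the secondary TBS and the TBDPS ether under pyridine-buffered conditions, and frees O6 and O3.

Step 16
Reactants: 23 ene-1,4-diol tert-butyl ester
Product: 24 cis-β,γ-disubstituted γ-lactone with the C5=C4(C15H2OPMB)–C3H2OH arm on C6 and the C8(OTBS)–C9H2–C10(C14H2OTBDPS)=C1H–C2H2SPh arm on C7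
Conditions: KOt-Bu (0.2 equiv), THF, 0 °C; AcOH
Reagents that add atoms: none
Why: In this base-catalysed lactonisation (intramolecular transesterification, 5-exo-trig) the C6 alkoxide closes onto the tert-butyl ester and releases tert-butoxide as the chain carrier, O8 is silylated so only the 6,12-olide can form, its C6 and C7 arms are cis by virtue of steps 7 and 11, and the benzyl-type ether on O15 cannot migrate to the free O3.

Step 17
Reactants: 24 hydroxy lactone
Product: 26 lactone with C3 allylic chloride and C2 phenyl sulfide, via allylic mesylate 25 (not isolated)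
Conditions: MsCl, Et3N, CH2Cl2, −20 °C; then LiCl, DMF, 0 °C → rt
Reagents that add atoms: lithium chloride, [Li+].[Cl-]
Why: Mesylation and SN2 displacement by chloride at the primary allylic carbon should give the C3 chloride without allylic transposition or change of the C4=C5 geometry.

Step 18
Reactants: 26 chloro sulfide lactone
Product: 27 lactone with the C5=C4(C15H2OPMB)–C3H2Cl arm on C6 and the C8(OTBS)–C9H2–C10(C14H2OTBDPS)=C1H–C2H2SO2Ph arm on C7
Conditions: 30% H2O2, (NH4)6Mo7O24·4H2O (10 mol %), EtOH, 0 °C → rt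
Reagents that add atoms: hydrogen peroxide, OO
Why: In this molybdate-catalysed oxidation of the sulfide to the sulfone the electrophilic peroxomolybdate reacts at sulfur much faster than at the trisubstituted olefins, and the allylic chloride, the PMB ether and the silyl ethers should be inert to it.

Step 19
Reactants: 27 sulfonyl chloro lactone
Product: 29 bicyclic lactone with the ten-membered ring closed and PhSO2 on C2 (both C2 epimers), via potassium α-sulfonyl carbanion 28 (not isolated)
Conditions: KN(SiMe3)2 (1.05 equiv) added dropwise to 27 in THF (0.001 M), −78 °C; then −78 → 0 °C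
Reagents that add atoms: none
Why: KN(SiMe3)2 removes a proton from C2, α to the sulfonyl group, and the allylic carbanion 28 displaces chloride from the primary allylic carbon C3 in an intramolecular SN2 reaction that forms C2–C3. The closest known reaction type is the closure of ten-membered 1,5-diene rings by alkylation of sulfur-stabilised allylic carbanions with allylic halides. The carbocycle closes in a 10-exo-tet mode, the C–Cl bond lying outside the new ring, and no other ring is formed. The new centre at C2 is not controlled and need not be, since step 20 removes it, and C6–C8 and both olefin geometries are not touched. The step needs α- over γ-attack of the anion (the sulfonyl group holds the charge at C2 and C10 is fully substituted), SN2 over SN2′ (primary chloride; attack at C5 would give an eight-membered ring), ring closure over oligomerisation (high dilution, base added to the substrate, both arms held on one face of the cis-lactone and turned towards each other by the two cis ring olefins) and C2–H over C11–H deprotonation. The last should be secured by the higher acidity of the allylic sulfone, by the amine HN(SiMe3)2 that returns any lactone enolate to the sulfonyl anion, and by the C8 side chain, which shields the only enolate face that C3 could reach.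

Step 20
Reactants: 29 macrocyclic sulfone
Product: 30 bicyclic lactone with C2H2–C3H2 (O8 TBS, O14 TBDPS, O15 PMB)
Conditions: 6% Na(Hg), Na2HPO4, MeOH/THF (1:1), −20 °C
Reagents that add atoms: none
Why: Reductive desulfonylation by electron transfer from sodium amalgam (Julia-type C–S cleavage) gives an allyl anion that should be protonated at its less substituted end C2, which keeps C1=C10 in place and merges both C2 epimers, while the phosphate buffer protects the lactone.

Step 21
Reactants: 30 desulfonylated bicyclic lactone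
Product: 34 α-methylene lactone (C11=C13; O8 TBS, O14 TBDPS, O15 PMB), via lithium lactone enolate 31 (not isolated), via Mannich base 32 (not isolated), via trimethylammonium iodide 33 (not isolated)
Conditions: LiN(i-Pr)2, THF, −78 °C; [Me2N=CH2]I, −78 °C → rt; crude amine: MeI, MeOH, rt; then aqueous NaHCO3, CH2Cl2, rt
Reagents that add atoms: N,N-dimethylmethyleneiminium iodide, C=[N+](C)C.[I-]
Why: Mannich aminomethylation of the lactone enolate at C11, N-methylation and Hofmann-type elimination of trimethylamine install the exocyclic C11=C13 olefin, the lactone CH2 being the only carbon acid within reach of the amide base.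

Step 22
Reactants: 34 α-methylene lactone
Product: 35 C8 alcohol (O14 TBDPS, O15 PMB)
Conditions: camphor-10-sulfonic acid (0.3 equiv), MeOH/CH2Cl2 (1:1), 0 °C → rt
Reagents that add atoms: none
Why: Acid-catalysed methanolysis (silyl ether solvolysis) should remove the secondary TBS ether much faster than the TBDPS ether on O14, and neither the PMB ether nor the α-methylene lactone reacts with acid in methanol.

Step 23
Reactants: 35 C8 alcohol
Product: 36 C8 isovalerate (O14 TBDPS, O15 PMB)
Conditions: Me2CHCH2COCl, pyridine, DMAP (cat.), CH2Cl2, 0 °C → rt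
Reagents that add atoms: 3-methylbutanoyl chloride, CC(C)CC(=O)Cl
Why: DMAP-catalysed acylation of the only free hydroxyl group (O8) installs the isovalerate with retention at C8.

Step 24
Reactants: 36 C8 isovalerate
Product: 37 C14 alcohol (O15 PMB)
Conditions: Bu4NF, AcOH (1:1), THF, 0 °C → rt
Reagents that add atoms: none
Why: Fluoride desilylation of the TBDPS ether, buffered with acetic acid so that neither the α-methylene lactone nor the isovalerate meets free alkoxide, frees O14.

Step 25
Reactants: 37 C14 alcohol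
Product: 38 C14 aldehyde (O15 PMB)
Conditions: MnO2 (activated, excess), CH2Cl2, rt
Reagents that add atoms: none
Why: MnO2 oxidises the primary allylic alcohol to the conjugated aldehyde (allylic alcohol oxidation) and finds no second allylic hydroxyl because O15 still bears the PMB group.

Step 26
Reactants: 38 C14 aldehyde
Product: 39 target compound
Conditions: DDQ, CH2Cl2/pH 7 buffer (10:1), 0 °C
Reagents that add atoms: none
Why: Oxidative cleavage of the PMB ether by DDQ (benzylic hydride abstraction, then hydrolysis of the oxocarbenium ion) is neutral and short enough at 0 °C to leave the enal, the α-methylene lactone, the ester and the liberated allylic alcohol unchanged.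

**Compound list**

1 | but-2-yne-1,4-diol | OCC#CCO | starting material
2 | 4-{[tert-butyl(diphenyl)silyl]oxy}but-2-yn-1-ol | OCC#CCO[Si](c1ccccc1)(c1ccccc1)C(C)(C)C | intermediate
3 | sodium bis(2-methoxyethoxy) cyclic alkenylaluminate from 2 (five-membered O–Al–C=C–C ring, Al on C10) | [Na+].COCCO[Al-]1(OCCOC)OCC=C1CO[Si](c2ccccc2)(c2ccccc2)C(C)(C)C | intermediate
4 | (Z)-4-{[tert-butyl(diphenyl)silyl]oxy}-3-iodobut-2-en-1-ol | OC/C=C(\I)CO[Si](c1ccccc1)(c1ccccc1)C(C)(C)C | intermediate
5 | tert-butyl{[(Z)-2-iodo-4-(phenylsulfanyl)but-2-en-1-yl]oxy}diphenylsilane | c1ccccc1SC/C=C(\I)CO[Si](c1ccccc1)(c1ccccc1)C(C)(C)C | intermediate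
6 | ethyl (E)-3-({[tert-butyl(diphenyl)silyl]oxy}methyl)-5-(phenylsulfanyl)pent-3-enoate | CCOC(=O)C/C(CO[Si](c1ccccc1)(c1ccccc1)C(C)(C)C)=C\CSc1ccccc1 | intermediate
7 | (E)-3-({[tert-butyl(diphenyl)silyl]oxy}methyl)-5-(phenylsulfanyl)pent-3-enal | O=CC/C(CO[Si](c1ccccc1)(c1ccccc1)C(C)(C)C)=C\CSc1ccccc1 | intermediate
8 | 4-tert-butoxy-4-oxobutanoic acid | CC(C)(C)OC(=O)CCC(=O)O | starting material
9 | (R)-4-benzyl-1,3-oxazolidin-2-one | O=C1N[C@H](Cc2ccccc2)CO1 | starting material
10 | 4-tert-butoxy-4-oxobutanoic pivalic anhydride | CC(C)(C)OC(=O)CCC(=O)OC(=O)C(C)(C)C | intermediate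
11 | tert-butyl 4-[(4R)-4-benzyl-2-oxo-1,3-oxazolidin-3-yl]-4-oxobutanoate | CC(C)(C)OC(=O)CCC(=O)N1[C@H](Cc2ccccc2)COC1=O | intermediate
12 | dibutylboron (Z)-enolate of 11 | CCCCB(CCCC)O/C(=C\CC(=O)OC(C)(C)C)N1[C@H](Cc2ccccc2)COC1=O | intermediate
13 | syn-aldol imide, tert-butyl (3R,4S,6E)-3-{[(4R)-4-benzyl-2-oxo-1,3-oxazolidin-3-yl]carbonyl}-6-({[tert-butyl(diphenyl)silyl]oxy}methyl)-4-hydroxy-8-(phenylsulfanyl)oct-6-enoate | O=C(N1[C@H](Cc2ccccc2)COC1=O)[C@H](CC(=O)OC(C)(C)C)[C@@H](O)C/C(CO[Si](c1ccccc1)(c1ccccc1)C(C)(C)C)=C\CSc1ccccc1 | intermediate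
14 | Weinreb amide, tert-butyl (3R,4S,6E)-6-({[tert-butyl(diphenyl)silyl]oxy}methyl)-4-hydroxy-3-[methoxy(methyl)carbamoyl]-8-(phenylsulfanyl)oct-6-enoate | CON(C)C(=O)[C@H](CC(=O)OC(C)(C)C)[C@@H](O)C/C(CO[Si](c1ccccc1)(c1ccccc1)C(C)(C)C)=C\CSc1ccccc1 | intermediate
15 | O8 TBS ether of 14 | CON(C)C(=O)[C@H](CC(=O)OC(C)(C)C)[C@@H](O[Si](C)(C)C(C)(C)C)C/C(CO[Si](c1ccccc1)(c1ccccc1)C(C)(C)C)=C\CSc1ccccc1 | intermediate
16 | (E)-propenyl ketone at C6 (enone), C7 and C8 as in 15 | C/C=C/C(=O)[C@H](CC(=O)OC(C)(C)C)[C@@H](O[Si](C)(C)C(C)(C)C)C/C(CO[Si](c1ccccc1)(c1ccccc1)C(C)(C)C)=C\CSc1ccccc1 | intermediate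
17 | (6S)-allylic alcohol from 16 (O6 anti to C11, C11 syn to O8) | C/C=C/[C@H](O)[C@H](CC(=O)OC(C)(C)C)[C@@H](O[Si](C)(C)C(C)(C)C)C/C(CO[Si](c1ccccc1)(c1ccccc1)C(C)(C)C)=C\CSc1ccccc1 | intermediate
18 | 2-methylidenepropane-1,3-diol | C=C(CO)CO | starting material
19 | 2-{[(4-methoxybenzyl)oxy]methyl}prop-2-en-1-ol | C=C(CO)COCc1ccc(OC)cc1 | intermediate
20 | O6 chloro(diisopropyl)silyl ether of 17 | C/C=C/[C@H](O[Si](Cl)(C(C)C)C(C)C)[C@H](CC(=O)OC(C)(C)C)[C@@H](O[Si](C)(C)C(C)(C)C)C/C(CO[Si](c1ccccc1)(c1ccccc1)C(C)(C)C)=C\CSc1ccccc1 | intermediate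
21 | mixed diisopropylsilyl ketal of 17 (O6) and 19 (O3) | C/C=C/[C@H](O[Si](C(C)C)(C(C)C)OCC(=C)COCc1ccc(OC)cc1)[C@H](CC(=O)OC(C)(C)C)[C@@H](O[Si](C)(C)C(C)(C)C)C/C(CO[Si](c1ccccc1)(c1ccccc1)C(C)(C)C)=C\CSc1ccccc1 | intermediate
22 | 2,2-diisopropyl-4,7-dihydro-1,3,2-dioxasilepine holding O6–C6–C5=C4(C15H2OPMB)–C3–O3, C7 chain on C6 | CC(C)[Si]1(C(C)C)OC/C(COCc2ccc(OC)cc2)=C\[C@H](O1)[C@H](CC(=O)OC(C)(C)C)[C@@H](O[Si](C)(C)C(C)(C)C)C/C(CO[Si](c2ccccc2)(c2ccccc2)C(C)(C)C)=C\CSc2ccccc2 | intermediate
23 | ene-1,4-diol tert-butyl ester (O6–H, O3–H; C3 cis to C6) | OC/C(COCc1ccc(OC)cc1)=C\[C@H](O)[C@H](CC(=O)OC(C)(C)C)[C@@H](O[Si](C)(C)C(C)(C)C)C/C(CO[Si](c1ccccc1)(c1ccccc1)C(C)(C)C)=C\CSc1ccccc1 | intermediate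
24 | cis-γ-lactone (6,12-olide) with C3 hydroxyl and C2 phenyl sulfide | O=C1C[C@H]([C@@H](O[Si](C)(C)C(C)(C)C)C/C(CO[Si](c2ccccc2)(c2ccccc2)C(C)(C)C)=C\CSc2ccccc2)[C@H](/C=C(/COCc2ccc(OC)cc2)CO)O1 | intermediate
25 | C3 mesylate of 24 | O=C1C[C@H]([C@@H](O[Si](C)(C)C(C)(C)C)C/C(CO[Si](c2ccccc2)(c2ccccc2)C(C)(C)C)=C\CSc2ccccc2)[C@H](/C=C(/COCc2ccc(OC)cc2)COS(C)(=O)=O)O1 | intermediate
26 | cis-γ-lactone with C3 chloride and C2 phenyl sulfide | O=C1C[C@H]([C@@H](O[Si](C)(C)C(C)(C)C)C/C(CO[Si](c2ccccc2)(c2ccccc2)C(C)(C)C)=C\CSc2ccccc2)[C@H](/C=C(/COCc2ccc(OC)cc2)CCl)O1 | intermediate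
27 | cis-γ-lactone with C3 chloride and C2 phenyl sulfone (ring-closure precursor) | O=C1C[C@H]([C@@H](O[Si](C)(C)C(C)(C)C)C/C(CO[Si](c2ccccc2)(c2ccccc2)C(C)(C)C)=C\CS(=O)(=O)c2ccccc2)[C@H](/C=C(/COCc2ccc(OC)cc2)CCl)O1 | intermediate
28 | potassium C2 α-sulfonyl carbanion of 27 | O=C1C[C@H]([C@@H](O[Si](C)(C)C(C)(C)C)C/C(CO[Si](c2ccccc2)(c2ccccc2)C(C)(C)C)=C\[CH-]S(=O)(=O)c2ccccc2)[C@H](/C=C(/COCc2ccc(OC)cc2)CCl)O1.[K+] | intermediate
29 | bicyclic 6,12-olide with closed ten-membered ring, PhSO2 on C2 (C2 epimers), O8 TBS, O14 TBDPS, O15 PMB | O=C1O[C@H]2/C=C(/COCc3ccc(OC)cc3)CC(S(=O)(=O)c3ccccc3)/C=C(/CO[Si](c3ccccc3)(c3ccccc3)C(C)(C)C)C[C@H](O[Si](C)(C)C(C)(C)C)[C@H]2C1 | intermediate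
30 | desulfonylated bicyclic 6,12-olide (C11H2), O8 TBS, O14 TBDPS, O15 PMB | O=C1O[C@H]2/C=C(/COCc3ccc(OC)cc3)CC/C=C(/CO[Si](c3ccccc3)(c3ccccc3)C(C)(C)C)C[C@H](O[Si](C)(C)C(C)(C)C)[C@H]2C1 | intermediate
31 | lithium enolate of 30 (C11=C12–OLi) | [Li]OC=1O[C@H]2/C=C(/COCc3ccc(OC)cc3)CC/C=C(/CO[Si](c3ccccc3)(c3ccccc3)C(C)(C)C)C[C@H](O[Si](C)(C)C(C)(C)C)[C@H]2C=1 | intermediate
32 | C11 (dimethylamino)methyl lactone (Mannich base, C11 epimers) | O=C1O[C@H]2/C=C(/COCc3ccc(OC)cc3)CC/C=C(/CO[Si](c3ccccc3)(c3ccccc3)C(C)(C)C)C[C@H](O[Si](C)(C)C(C)(C)C)[C@H]2C1CN(C)C | intermediate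
33 | trimethylammonium iodide of 32 | O=C1O[C@H]2/C=C(/COCc3ccc(OC)cc3)CC/C=C(/CO[Si](c3ccccc3)(c3ccccc3)C(C)(C)C)C[C@H](O[Si](C)(C)C(C)(C)C)[C@H]2C1C[N+](C)(C)C.[I-] | intermediate
34 | α-methylene lactone, O8 TBS, O14 TBDPS, O15 PMB | C=C1C(=O)O[C@H]2/C=C(/COCc3ccc(OC)cc3)CC/C=C(/CO[Si](c3ccccc3)(c3ccccc3)C(C)(C)C)C[C@H](O[Si](C)(C)C(C)(C)C)[C@@H]12 | intermediate
35 | α-methylene lactone with free C8 hydroxyl, O14 TBDPS, O15 PMB | C=C1C(=O)O[C@H]2/C=C(/COCc3ccc(OC)cc3)CC/C=C(/CO[Si](c3ccccc3)(c3ccccc3)C(C)(C)C)C[C@H](O)[C@@H]12 | intermediate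
36 | C8 isovalerate, O14 TBDPS, O15 PMB | C=C1C(=O)O[C@H]2/C=C(/COCc3ccc(OC)cc3)CC/C=C(/CO[Si](c3ccccc3)(c3ccccc3)C(C)(C)C)C[C@H](OC(=O)CC(C)C)[C@@H]12 | intermediate
37 | C8 isovalerate with free C14 hydroxyl, O15 PMB | C=C1C(=O)O[C@H]2/C=C(/COCc3ccc(OC)cc3)CC/C=C(/CO)C[C@H](OC(=O)CC(C)C)[C@@H]12 | intermediate
38 | C8 isovalerate C14 aldehyde, O15 PMB | C=C1C(=O)O[C@H]2/C=C(/COCc3ccc(OC)cc3)CC/C=C(/C=O)C[C@H](OC(=O)CC(C)C)[C@@H]12 | intermediate
39 | target: (6S,7R,8S) cis-fused α-methylene 6,12-olide with 8-O-isovalerate, C14 aldehyde, C15 hydroxymethyl, both ring olefins cis in the ring | C=C1C(=O)O[C@H]2/C=C(/CO)CC/C=C(/C=O)C[C@H](OC(=O)CC(C)C)[C@@H]12 | target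

**Step count and risks**

Total: 26 steps. Longest linear sequence: 24 steps (steps 1–5, 7–11 and 13–26).

Steps most likely to fail:

1. Step 19 (ring closure). The base may also reach C11–H, and the lactone enolate could then be alkylated by C3 across the lactone to a six-membered ring, or chains could couple with each other faster than the ten-membered ring closes. The fallback changes the oxidation level of C12 so that C2–H is the only carbon acid. It sets out from 27: i-Bu2AlH at −78 °C should give lactol F1, and MeOH with pyridinium p-toluenesulfonate the methyl acetal F2. The same KN(SiMe3)2 closure should then give the macrocyclic sulfone acetal F3, and sodium amalgam as in step 20 the desulfonylated acetal F4. Aqueous acetic acid should give the macrocyclic lactol F5, and PhI(OAc)2 with catalytic TEMPO oxidises it to 30, where the route is rejoined.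

2. Step 20 (desulfonylation). The allyl anion may be protonated at C10 instead of C2, which moves the double bond to C1=C2. The C1=C10 geometry may be lost at the radical or anion stage, and methoxide may open the lactone. The fallback replaces electron transfer by hydride substitution through a π-allylpalladium complex. It sets out from 29 and goes straight to 30 with catalytic Pd(PPh3)4 and NaBH4 in THF/i-PrOH at 0 °C: zerovalent palladium ionises the allylic sulfone and hydride is delivered to the less substituted terminus C2. No new compound is passed.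

3. Step 14 (tethered metathesis). Initiation at the two hindered olefins may be slow, sulfur may tie up the ruthenium carbene, and intermolecular metathesis may then compete. The fallback uses an acyl tether and a five-membered ring in place of the silicon tether. It sets out from 17 and 19: MnO2 should oxidise 19 to 2-{[(4-methoxybenzyl)oxy]methyl}prop-2-enal F6, and NaClO2/NaH2PO4/2-methylbut-2-ene should take this on to the acrylic acid F7. Yamaguchi esterification of 17 (2,4,6-Cl3C6H2COCl, Et3N, DMAP) gives the acrylate F8, and ring-closing metathesis gives the butenolide F9, in which C3 is the lactone carbonyl and is cis to C6 by the ring. i-Bu2AlH at −78 °C should give the lactol F10, and NaBH4/CeCl3·7H2O opens it to diol 23, where the route is rejoined.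

**Further compounds**

F1 | step 19 | lactol from 27 (C12 hemiacetal, arms unchanged) | OC1C[C@H]([C@@H](O[Si](C)(C)C(C)(C)C)C/C(CO[Si](c2ccccc2)(c2ccccc2)C(C)(C)C)=C\CS(=O)(=O)c2ccccc2)[C@H](/C=C(/COCc2ccc(OC)cc2)CCl)O1
F2 | step 19 | methyl acetal of F1 | COC1C[C@H]([C@@H](O[Si](C)(C)C(C)(C)C)C/C(CO[Si](c2ccccc2)(c2ccccc2)C(C)(C)C)=C\CS(=O)(=O)c2ccccc2)[C@H](/C=C(/COCc2ccc(OC)cc2)CCl)O1
F3 | step 19 | macrocyclic sulfone methyl acetal (C2 epimers) | COC1O[C@H]2/C=C(/COCc3ccc(OC)cc3)CC(S(=O)(=O)c3ccccc3)/C=C(/CO[Si](c3ccccc3)(c3ccccc3)C(C)(C)C)C[C@H](O[Si](C)(C)C(C)(C)C)[C@H]2C1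
F4 | step 19 | desulfonylated macrocyclic methyl acetal | COC1O[C@H]2/C=C(/COCc3ccc(OC)cc3)CC/C=C(/CO[Si](c3ccccc3)(c3ccccc3)C(C)(C)C)C[C@H](O[Si](C)(C)C(C)(C)C)[C@H]2C1
F5 | step 19 | macrocyclic lactol | OC1O[C@H]2/C=C(/COCc3ccc(OC)cc3)CC/C=C(/CO[Si](c3ccccc3)(c3ccccc3)C(C)(C)C)C[C@H](O[Si](C)(C)C(C)(C)C)[C@H]2C1
F0 | step 20 | none | none
F6 | step 14 | 2-{[(4-methoxybenzyl)oxy]methyl}prop-2-enal | C=C(C=O)COCc1ccc(OC)cc1
F7 | step 14 | 2-{[(4-methoxybenzyl)oxy]methyl}prop-2-enoic acid | C=C(COCc1ccc(OC)cc1)C(=O)O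
F8 | step 14 | O6 acrylate ester of 17 with F7 | C/C=C/[C@H](OC(=O)C(=C)COCc1ccc(OC)cc1)[C@H](CC(=O)OC(C)(C)C)[C@@H](O[Si](C)(C)C(C)(C)C)C/C(CO[Si](c1ccccc1)(c1ccccc1)C(C)(C)C)=C\CSc1ccccc1
F9 | step 14 | butenolide O6–C3(=O)–C4(C15H2OPMB)=C5–C6 carrying the C7 chain | O=C1O[C@@H](C=C1COCc2ccc(OC)cc2)[C@H](CC(=O)OC(C)(C)C)[C@@H](O[Si](C)(C)C(C)(C)C)C/C(CO[Si](c2ccccc2)(c2ccccc2)C(C)(C)C)=C\CSc2ccccc2
F10 | step 14 | lactol from F9 | OC1O[C@@H](C=C1COCc2ccc(OC)cc2)[C@H](CC(=O)OC(C)(C)C)[C@@H](O[Si](C)(C)C(C)(C)C)C/C(CO[Si](c2ccccc2)(c2ccccc2)C(C)(C)C)=C\CSc2ccccc2
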